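**Strategy.** Lamesticumin C is cut at C12–C13 into two decalins that both descend from one cyclohexenone, (R)-2,4-dimethyl-4-[(E)-prop-1-enyl]cyclohex-2-enone (future ring A or ring E). The route rests on a [3+3] annulation that builds ring B: the but-1-ene-2,4-diyl unit C6–C7–C8(=CH2) is stitched onto C5 and C9, the two carbons that flank quaternary C10. In one flask a 3-bromobut-3-enylzinc reagent adds to the enone β-carbon C5, then the vinyl bromide closes onto the propenyl carbon C9 by a Heck reaction, which leaves the exocyclic methylene and a 9-vinyl group. The vinyl group later becomes the C11–C12 linker to a ring D/E vinylogous ester.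

Key step: step 4

Numbering: onocerane numbering throughout (ring A C1–C5, C10; ring B C5–C10 with the exocyclic methylene carbon C26 on C8; linker C11–C12; ring D C13–C18; ring E C17–C22); α/β as in the usual terpenoid drawing, with the C10 and C18 methyl groups β.

Assumption: the enantiomer of the prolinamide catalyst in step 1 is the one that delivers (R)-3; its sense of induction is taken by analogy with other α-branched aldehydes.

Step 1
Reactants: 1 2-methylpent-4-enal (racemic); 2 pent-1-en-3-one
Product: 3 (R)-4-allyl-2,4-dimethylcyclohex-2-en-1-one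
Conditions: N-(4-dodecylphenylsulfonyl)prolinamide (20 mol %), BnNH2, 4 Å MS, ClCH2CH2Cl, 25 °C
Reagents that add atoms: none
Why: Organocatalytic Robinson annulation: the catalyst-bound enamine of the α-branched aldehyde adds to the vinyl ketone and sets the quaternary carbon (future C10 and C18) under catalyst control, and aldol condensation through the ethyl CH2 closes the 2-methylcyclohexenone.

Step 2
Reactants: 3 (R)-4-allyl-2,4-dimethylcyclohex-2-en-1-one
Product: 4 (R)-2,4-dimethyl-4-[(E)-prop-1-en-1-yl]cyclohex-2-en-1-one
Conditions: RuHCl(CO)(PPh3)3 (2 mol %), toluene, 80 °C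
Reagents that add atoms: none
Why: Ruthenium hydride-catalysed alkene isomerisation (hydrometalation/β-hydride elimination) should move the terminal double bond one position to the favoured E-propenyl group; it cannot pass the quaternary carbon, whose configuration is untouched.

Step 3
Reactants: 5 3-bromobut-3-en-1-ol
Product: 6 2-bromo-4-iodobut-1-ene
Conditions: I2, PPh3, imidazole, CH2Cl2, 0 to 25 °C
Reagents that add atoms: iodine, II
Why: Appel-type iodination of the primary alcohol through its alkoxyphosphonium salt (SN2); the vinyl bromide is inert.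

Step 4
Reactants: 4 (R)-2,4-dimethyl-4-[(E)-prop-1-en-1-yl]cyclohex-2-en-1-one; 6 2-bromo-4-iodobut-1-ene
Product: 9 rings A/B silyl enol ether (3-trimethylsilyloxy-Δ3; 4,10β-dimethyl; 5α-H; 8-methylidene; 9β-vinyl), via (3-bromobut-3-enyl)zinc iodide 7 (not isolated), via monocyclic silyl enol ether 8 (not isolated)
Conditions: 6, Zn dust, LiCl, THF, 25 °C; then 4, CuBr·SMe2 (10 mol %), Me3SiCl, DMPU, 0 to 25 °C; then Pd(PPh3)4 (10 mol %), Et3N, 70 °C, same flask
Reagents that add atoms: chlorotrimethylsilane, C[Si](C)(C)Cl
Why: Zinc inserts into the C–I bond of 6, and copper-catalysed, silyl chloride-accelerated 1,4-addition of alkylzinc 7 to enone 4 forms C5–C6 and traps the enolate as silyl enol ether 8; zerovalent palladium then inserts into the vinyl C8–Br bond, the alkenylpalladium adds across the propenyl C9=C11 bond, and β-hydride elimination toward the C12 methyl releases 1,4-diene 9 (C8–C9 formed). The closest known reaction types are the conjugate addition of functionalised alkylzinc halides to enones and the intramolecular Heck reaction of 2-bromo-1-alkenes with an Alder-ene-type outcome, merged here into a [3+3] methylenecyclohexane annulation. Ring B closes by 6-exo-trig carbopalladation. C5 is controlled by quaternary C10: axial attack anti to the pseudoaxial propenyl group should put C6 cis to the C10 methyl, which is the trans-decalin relation; C9 is set in a chair-like transition state with the C10 methyl axial and C11 equatorial, giving 9α-H. The step needs chemoselective addition to the enone (the unactivated propenyl group does not accept the organocopper), 6-exo closure rather than 7-endo closure or attack on the tetrasubstituted silyl enol ether (secured by ring size and steric shielding), and elimination away from the ring C9–H (the freely rotating methyl supplies the syn hydrogen).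

Step 5
Reactants: 9 rings A/B silyl enol ether
Product: 10 (5α-H,9α-H,10β-CH3)-5-ethenyl-1,1,4a-trimethyl-6-methylideneoctahydronaphthalen-2(1H)-one (3-oxo; 4,4-dimethyl; 8-methylidene; 9β-vinyl)
Conditions: MeLi, THF, 0 °C; then MeI, DMPU, −78 to 0 °C
Reagents that add atoms: iodomethane, CI
Why: Methyllithium cleaves the silyl enol ether to the regiodefined C3/C4 lithium enolate, and enolate C-methylation at C4 completes the gem-dimethyl group; C4 is no stereocentre and C5, C9 and C10 are not enolisable.

Step 6
Reactants: 10 rings A/B ketone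
Product: 11 3β-alcohol (3S) of 10
Conditions: NaBH4, MeOH, 0 °C
Reagents that add atoms: none
Why: Carbonyl reduction with axial hydride delivery from the α-face, away from the axial 4β- and 10β-methyl groups, should give the equatorial 3β-alcohol.

Step 7
Reactants: 11 3β-alcohol
Product: 12 9β-(2-iodoethyl)-8-methylidene-4,4,10β-trimethyl-trans-decalin-3β-ol (C12 iodide)
Conditions: (Sia)2BH (2.2 equiv, from BH3·SMe2 and 2-methylbut-2-ene), THF, 0 °C; then I2, NaOMe, MeOH, 0 to 25 °C
Reagents that add atoms: iodine, II
Why: Hydroboration–iodination: the bulky dialkylborane should select the monosubstituted C11=C12 vinyl group over the hindered 1,1-disubstituted exocyclic methylene, and base-induced iodinolysis of the primary alkylborane gives the C12 iodide without touching a stereocentre.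

Step 8
Reactants: 4 (R)-2,4-dimethyl-4-[(E)-prop-1-en-1-yl]cyclohex-2-en-1-one; 13 2-methylallylmagnesium chloride
Product: 15 ring E ketone 2,2,4-trimethyl-3-(2-methylprop-2-enyl)-4-[(E)-prop-1-enyl]cyclohexan-1-one (C17 chain cis to the C18 methyl), via silyl enol ether 14 (not isolated)
Conditions: 13, CuBr·SMe2 (20 mol %), Me3SiCl, THF, −78 °C; then MeLi, 0 °C; then MeI, DMPU, −78 to 0 °C
Reagents that add atoms: iodomethane, CI
Why: Conjugate addition–enolate alkylation: copper-mediated allylation at the enone β-carbon C17 anti to the propenyl group on C18 sets the trans relation of C16 and C13, and the silyl enol ether, unmasked with methyllithium, is C-methylated to give the C22 gem-dimethyl group.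

Step 9
Reactants: 15 ring E ketone
Product: 16 methyl 1,3,3-trimethyl-4-oxo-2-(2-oxopropyl)cyclohexane-1-carboxylate (ester carbon C13 and C17 chain trans)
Conditions: O3, NaOH, MeOH, CH2Cl2, −78 °C
Reagents that add atoms: ozone, O=[O+][O-]; methanol, CO
Why: Ozonolysis in methanolic sodium hydroxide should cleave both alkenes, the 1,1-disubstituted one to the C15 methyl ketone and the propenyl group (through its methoxy hydroperoxide and hemiacetal) to the C13 methyl ester; C17 and C18 carry no acidic hydrogen.

Step 10
Reactants: 16 keto ester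
Product: 18 trans-fused 2,5,5,8a-tetramethyloctahydronaphthalene-1,3,6-trione (ring D/E; C14 methyl), via trione 17 (not isolated)
Conditions: KOtBu, THF, 0 to 25 °C; then MeI, MeOH–H2O, 50 °C
Reagents that add atoms: iodomethane, CI
Why: Intramolecular Claisen condensation of the C14 methyl-ketone enolate onto the C13 ester closes ring D as the 1,3-diketone (six-membered, driven by deprotonation of the product), and its stabilised enolate is C-methylated at C14 in protic medium, where the C21 ketone is not enolised.

Step 11
Reactants: 18 methylated trione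
Product: 19 trans-fused 3,6,6-trimethoxy-2,5,5,8a-tetramethyl-4a,5,6,7,8,8a-hexahydronaphthalen-1(4H)-one (C13 carbonyl; C15 methoxy; C21 dimethyl ketal)
Conditions: HC(OMe)3, MeOH, TsOH (5 mol %), 40 °C
Reagents that add atoms: trimethyl orthoformate, COC(OC)OC
Why: Acid-catalysed enol etherification under equilibrating conditions should place the methoxy group on the less hindered C15 and leave the carbonyl at C13 beside quaternary C18, while acetalisation turns the C21 ketone into its dimethyl ketal.

Step 12
Reactants: 12 C12 iodide; 19 vinylogous ester ketal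
Product: 22 lamesticumin C, via dilithio species 20 (not isolated), via tertiary carbinol 21 (not isolated)
Conditions: t-BuLi (3.2 equiv), Et2O–pentane, −78 °C; CeCl3, then 19, THF, −78 to 0 °C; then 1 M HCl, THF, 25 °C
Reagents that add atoms: water, O
Why: After deprotonation of the C3 hydroxyl, lithium–iodine exchange gives the primary organometallic, which adds 1,2 to the C13 carbonyl; aqueous acid then ionises the tertiary allylic alcohol, hydrolyses the methoxyallyl cation to the transposed C13=C14–C15=O enone (Stork–Danheiser transposition) and cleaves the ketal, without touching a stereocentre.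

**Compound list**

1 | 2-methylpent-4-enal (racemic) | C=CCC(C)C=O | starting material
2 | pent-1-en-3-one | CCC(=O)C=C | starting material
3 | (R)-4-allyl-2,4-dimethylcyclohex-2-en-1-one | O=C1CC[C@](C)(CC=C)C=C1C | intermediate
4 | (R)-2,4-dimethyl-4-[(E)-prop-1-en-1-yl]cyclohex-2-en-1-one | O=C1CC[C@](C)(/C=C/C)C=C1C | intermediate
5 | 3-bromobut-3-en-1-ol | OCCC(Br)=C | starting material
6 | 2-bromo-4-iodobut-1-ene | ICCC(Br)=C | intermediate
7 | (3-bromobut-3-en-1-yl)zinc iodide | I[Zn]CCC(Br)=C | intermediate
8 | trimethylsilyl enol ether of the conjugate adduct: 3-(3-bromobut-3-enyl)-2,4-dimethyl-4-[(E)-propenyl]-1-(trimethylsilyloxy)cyclohex-1-ene, butenyl chain (C5) cis to the C10 methyl | C=C(Br)CC[C@H]1C(C)=C(O[Si](C)(C)C)CC[C@]1(C)/C=C/C | intermediate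
9 | rings A/B silyl enol ether: 3-(trimethylsilyloxy)-Δ3, 4,10β-dimethyl, 5α-H, 8-methylidene, 9β-vinyl (9α-H) | C=C1CC[C@H]2C(C)=C(O[Si](C)(C)C)CC[C@]2(C)[C@H]1C=C | intermediate
10 | (5α-H,9α-H,10β-CH3)-5-ethenyl-1,1,4a-trimethyl-6-methylideneoctahydronaphthalen-2(1H)-one | C=C1CC[C@H]2C(C)(C)C(=O)CC[C@]2(C)[C@H]1C=C | intermediate
11 | 3β-alcohol (3S) of 10: 9β-vinyl-8-methylidene-4,4,10β-trimethyl-trans-decalin-3β-ol | C=C1CC[C@H]2C(C)(C)[C@@H](O)CC[C@]2(C)[C@H]1C=C | intermediate
12 | 9β-(2-iodoethyl)-8-methylidene-4,4,10β-trimethyl-trans-decalin-3β-ol | C=C1CC[C@H]2C(C)(C)[C@@H](O)CC[C@]2(C)[C@H]1CCI | intermediate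
13 | 2-methylallylmagnesium chloride | CC(=C)C[Mg]Cl | starting material
14 | trimethylsilyl enol ether of the methallyl adduct (C17 chain cis to the C18 methyl) | C=C(C)C[C@H]1C(C)=C(O[Si](C)(C)C)CC[C@]1(C)/C=C/C | intermediate
15 | 2,2,4-trimethyl-3-(2-methylprop-2-enyl)-4-[(E)-prop-1-enyl]cyclohexan-1-one (C17 chain cis to the C18 methyl) | C=C(C)C[C@H]1C(C)(C)C(=O)CC[C@]1(C)/C=C/C | intermediate
16 | methyl 1,3,3-trimethyl-4-oxo-2-(2-oxopropyl)cyclohexane-1-carboxylate (ester and 2-oxopropyl trans) | CC(=O)C[C@H]1C(C)(C)C(=O)CC[C@]1(C)C(=O)OC | intermediate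
17 | trans-fused 5,5,8a-trimethyloctahydronaphthalene-1,3,6-trione (17α-H, 18β-CH3) | O=C1CC(=O)C[C@H]2C(C)(C)C(=O)CC[C@]12C | intermediate
18 | trans-fused 2,5,5,8a-tetramethyloctahydronaphthalene-1,3,6-trione (C14 epimers/enol) | O=C1C(C)C(=O)C[C@H]2C(C)(C)C(=O)CC[C@]12C | intermediate
19 | trans-fused 3,6,6-trimethoxy-2,5,5,8a-tetramethyl-4a,5,6,7,8,8a-hexahydronaphthalen-1(4H)-one | O=C1C(C)=C(OC)C[C@H]2C(C)(C)C(OC)(OC)CC[C@]12C | intermediate
20 | dilithio species of 12 (C3 lithium alkoxide, C12 alkyllithium) | C=C1CC[C@H]2C(C)(C)[C@@H](O[Li])CC[C@]2(C)[C@H]1CC[Li] | intermediate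
21 | tertiary carbinol from 1,2-addition at C13 (C13 epimers; C15 enol ether and C21 ketal intact) | C=C1CC[C@H]2C(C)(C)[C@@H](O)CC[C@]2(C)[C@H]1CCC1(O)C(C)=C(OC)C[C@H]2C(C)(C)C(OC)(OC)CC[C@]12C | intermediate
22 | lamesticumin C (3S,5R,9S,10R,17R,18S) | C=C1CC[C@H]2C(C)(C)[C@@H](O)CC[C@]2(C)[C@H]1CCC1=C(C)C(=O)C[C@H]2C(C)(C)C(=O)CC[C@]12C | target

**Step count and risks**

Total step count: 12. Longest linear sequence: 7 steps (1, 2, 4, 5, 6, 7, 12; the ring D/E branch 1, 2, 8, 9, 10, 11, 12 is equally long).

Steps most likely to fail:

1. Step 4. The conjugate addition may discriminate poorly between the two faces, because the methyl and propenyl groups on C10 are of similar size. Leftover alkylzinc may capture the alkenylpalladium by cross-coupling before the slow 6-exo insertion at the neopentyl alkene carbon. β-Hydride elimination and readdition may move the new double bonds into conjugation, and the silyl enol ether may hydrolyse. Fallback, setting out from 4 and returning at 10: copper-catalysed conjugate addition of [4-(trimethylsilyl)but-3-yn-1-yl]magnesium bromide with chlorotrimethylsilane would give silyl enol ether F1. Methyllithium and then iodomethane would give the 4,4-dimethyl ketone F2. Potassium carbonate in methanol would free the terminal alkyne F3. A Pd(OAc)2/PPh3-catalysed enyne cycloisomerisation (Alder-ene type) of the 1,7-enyne would then close ring B at C8–C9 and give 10.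

2. Step 12. The organometallic may deprotonate the hindered vinylogous ester at C16 instead of adding to the C13 carbonyl, the carbanion may be quenched by proton transfer, and the acid hydrolysis may cause migration of the exocyclic double bond. Fallback, setting out from 12 and 19 and returning at 22: deprotonation of 19 at C16 with LDA and O-sulfonylation with N-phenylbis(trifluoromethanesulfonimide) would give dienyl triflate F4. Lithium–iodine exchange on 12 followed by ZnCl2 would give alkylzinc F5. Pd(dppf)Cl2-catalysed Negishi coupling of the two would give dienol ether F6, and dilute HCl would hydrolyse its enol ether and ketal to 22.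

3. Step 10. O-Methylation may compete with C-methylation of the diketone enolate, and acylation at the neopentyl ester may be slow against reversible aldol reactions. Fallback, setting out from 4 and returning at 18: the conjugate addition and methylation of step 8, run with (2-methylidenebutyl)magnesium bromide, would give ketone F7. Ozonolysis in methanolic NaOH would give ethyl ketone ester F8, which KOtBu would close by Claisen condensation directly to 18, with the C14 methyl already in place.

Further compounds
F1 | step 4 | trimethylsilyl enol ether of the 4-(trimethylsilyl)but-3-ynyl adduct (C5 chain cis to the C10 methyl) | C[Si](C)(C)C#CCC[C@H]1C(C)=C(O[Si](C)(C)C)CC[C@]1(C)/C=C/C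
F2 | step 4 | 2,2,4-trimethyl-4-[(E)-prop-1-enyl]-3-[4-(trimethylsilyl)but-3-ynyl]cyclohexan-1-one | C[Si](C)(C)C#CCC[C@H]1C(C)(C)C(=O)CC[C@]1(C)/C=C/C
F3 | step 4 | 3-(but-3-ynyl)-2,2,4-trimethyl-4-[(E)-prop-1-enyl]cyclohexan-1-one | C#CCC[C@H]1C(C)(C)C(=O)CC[C@]1(C)/C=C/C
F4 | step 12 | dienyl triflate of 19 (C13 triflate, C15 methoxy, Δ13 and Δ15) | O=S(=O)(OC1=C(C)C(OC)=C[C@H]2C(C)(C)C(OC)(OC)CC[C@]12C)C(F)(F)F
F5 | step 12 | alkylzinc chloride from 12 (C3 lithium alkoxide) | C=C1CC[C@H]2C(C)(C)[C@@H](O[Li])CC[C@]2(C)[C@H]1CC[Zn]Cl
F6 | step 12 | coupled dienol ether (C15 methoxy diene, C21 dimethyl ketal) | C=C1CC[C@H]2C(C)(C)[C@@H](O)CC[C@]2(C)[C@H]1CCC1=C(C)C(OC)=C[C@H]2C(C)(C)C(OC)(OC)CC[C@]12C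
F7 | step 10 | 2,2,4-trimethyl-3-(2-methylidenebutyl)-4-[(E)-prop-1-enyl]cyclohexan-1-one | C=C(CC)C[C@H]1C(C)(C)C(=O)CC[C@]1(C)/C=C/C
F8 | step 10 | methyl 1,3,3-trimethyl-4-oxo-2-(2-oxobutyl)cyclohexane-1-carboxylate | CCC(=O)C[C@H]1C(C)(C)C(=O)CC[C@]1(C)C(=O)OC
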